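## Retrosynthetic overview

1. The target comes from its C7/C8 diol by selective acetylation of the secondary C8–OH; the diol comes from its 7,8-acetonide (atom labels are the isochromene locants of the target).
2. The pyran ring is formed second: Sonogashira coupling of a 2,3-dichlorocyclohexenone with the (E,E)-dienyne at the β-chloride (C4a–C4), then 6-endo oxa-conjugate addition of the C1 hydroxyl (O2–C3).
3. The carbocycle is formed first, in the key step: Cp2TiCl opens a terminal epoxide to the C8a radical, which closes onto the CCl2 carbon of a trichlorovinyl ketone and expels chlorine. This forms C4a–C8a, sets C8a and leaves both chlorines in place.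
4. The epoxy ketone comes from D-erythronolactone (C7/C8 cis-diol from the chiral pool, C7 methyl by enolate alkylation), a sulfur-ylide CH2 (C1) and trichloroethylene (C4a, C5).
5. The dienyne comes from (R)-2-methylbutan-1-ol by Wittig and Horner–Wadsworth–Emmons olefinations.

Assumption: the side-chain stereocentre is R as written in the SMILES, and (R)-2-methylbutan-1-ol is purchasable as the single enantiomer.

## Route

Step 1
Reactants: 1 D-erythrono-1,4-lactone
Product: 2 (3aR,6aR)-2,2-dimethyldihydrofuro[3,4-d][1,3]dioxol-4(3aH)-one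
Conditions: 2,2-dimethoxypropane, TsOH·H2O (cat.), acetone, rt
Reagents that add atoms: 2,2-dimethoxypropane, COC(C)(C)OC
Why: Acid-catalysed acetonide formation (transketalisation) on the cis-diol; the two stereocentres (future C7 and C8) come unchanged from the chiral pool.

Step 2
Reactants: 2 (3aR,6aR)-2,2-dimethyldihydrofuro[3,4-d][1,3]dioxol-4(3aH)-one
Product: 4 (3aR,6aR)-2,2,3a-trimethyldihydrofuro[3,4-d][1,3]dioxol-4(3aH)-one, via lithium enolate 3 (not isolated)
Conditions: LiN(i-Pr)2, THF, –78 °C; then MeI, DMPU, –78 → –40 °C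
Reagents that add atoms: iodomethane, CI
Why: Lactone enolate C-alkylation; the enolate is planar at C7, but methyl can enter only on the face that keeps the two five-membered rings cis-fused, so C8 regenerates C7 with retention, and β-elimination of the C8 oxygen is slow because that C–O bond lies near the enolate plane.

Step 3
Reactants: 4 (3aR,6aR)-2,2,3a-trimethyldihydrofuro[3,4-d][1,3]dioxol-4(3aH)-one
Product: 5 (4R,5R)-5-(hydroxymethyl)-N-methoxy-N,2,2,4-tetramethyl-1,3-dioxolane-4-carboxamide
Conditions: MeNH(OMe)·HCl, i-PrMgCl, THF, –20 → 0 °C; aq. NH4Cl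
Reagents that add atoms: N,O-dimethylhydroxylamine hydrochloride, CNOC.Cl
Why: Weinreb amide formation by ring-opening aminolysis of the lactone with the magnesium amide; it frees the primary alcohol (future C8a) and arms C6 for a single carbanion addition.

Step 4
Reactants: 5 (4R,5R)-5-(hydroxymethyl)-N-methoxy-N,2,2,4-tetramethyl-1,3-dioxolane-4-carboxamide
Product: 6 (4R,5S)-5-formyl-N-methoxy-N,2,2,4-tetramethyl-1,3-dioxolane-4-carboxamide
Conditions: Dess–Martin periodinane, CH2Cl2, 0 °C → rt
Reagents that add atoms: none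
Why: Dess–Martin oxidation of the primary alcohol under near-neutral conditions leaves the acetonide, the amide and the α-alkoxy centre (C8) untouched; the descriptor changes only through ligand priorities.

Step 5
Reactants: 6 (4R,5S)-5-formyl-N-methoxy-N,2,2,4-tetramethyl-1,3-dioxolane-4-carboxamide
Product: 7 (4R,5R)-N-methoxy-N,2,2,4-tetramethyl-5-(oxiran-2-yl)-1,3-dioxolane-4-carboxamide (both oxirane epimers)
Conditions: Me3S+ I–, KN(SiMe3)2, THF, –20 °C; then 6, –20 → 0 °C
Reagents that add atoms: trimethylsulfonium iodide, C[S+](C)C.[I-]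
Why: Corey–Chaykovsky epoxidation: the sulfonium ylide adds to the aldehyde and closes to the terminal epoxide without touching the Weinreb amide; the oxirane centre forms as a mixture, which is harmless because it becomes a planar radical in step 7.

Step 6
Reactants: 7 (4R,5R)-N-methoxy-N,2,2,4-tetramethyl-5-(oxiran-2-yl)-1,3-dioxolane-4-carboxamide; 8 trichloroethylene
Product: 10 2,3,3-trichloro-1-[(4R,5R)-2,2,4-trimethyl-5-(oxiran-2-yl)-1,3-dioxolan-4-yl]prop-2-en-1-one (both oxirane epimers), via trichlorovinyllithium 9 (not isolated)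
Conditions: 8, n-BuLi, THF/Et2O, –100 → –78 °C; then 7, –78 °C; aq. NH4Cl at –78 °C
Reagents that add atoms: none
Why: Weinreb ketone synthesis: trichlorovinyllithium (from deprotonation of trichloroethylene) adds once to the amide, the lithium chelate holding the tetrahedral stage until the cold quench, and the epoxide is inert to the carbenoid at –78 °C.

Step 7
Reactants: 10 2,3,3-trichloro-1-[(4R,5R)-2,2,4-trimethyl-5-(oxiran-2-yl)-1,3-dioxolan-4-yl]prop-2-en-1-one
Product: 11 (3aR,4R,7aR)-5,6-dichloro-4-(hydroxymethyl)-2,2,7a-trimethyl-3a,4-dihydro-1,3-benzodioxol-7(7aH)-one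
Conditions: Cp2TiCl2 (2.5 equiv), Mn dust, THF, rt; the green Cp2TiCl solution added over 3 h to 10 (0.01 M, THF), rt; aq. NaH2PO4
Reagents that add atoms: none
Why: Proposed new method: Cp2TiCl (trivalent titanium) opens the terminal epoxide homolytically at the more substituted carbon (titanocene epoxide opening, known) to give the secondary C8a radical with oxygen left on C1; since the acyl arm and the radical arm are cis on the dioxolane, the radical reaches the CCl2 terminus (β-carbon) of the trichlorovinyl ketone in a 6-endo-trig closure (attack at the α-carbon is disfavoured because it carries chlorine and is polarity-mismatched); the α-chloro-α-keto radical then restores the double bond by losing a β-chlorine, either as a chlorine atom or after reduction by a second Cp2TiCl to the titanium enolate, as in known radical vinylations with trichloroethylene and other β-halo acceptors and in titanocene epoxide cyclisations onto activated alkenes; both epoxide epimers give the same radical, and C8a is set in the ring closure with the bulky titanoxymethyl group on the convex face, anti to the cis-fused acetonide and trans to the C8 oxygen.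

Step 8
Reactants: 12 (R)-2-methylbutan-1-ol
Product: 14 (2E,4R)-2,4-dimethylhex-2-enal, via (R)-2-methylbutanal 13 (not isolated)
Conditions: Dess–Martin periodinane, ClCH2CH2Cl, 0 °C → rt; then Ph3P=C(CH3)CHO, 70 °C
Reagents that add atoms: 2-(triphenylphosphoranylidene)propanal, CC(C=O)=P(c1ccccc1)(c1ccccc1)c1ccccc1
Why: Dess–Martin oxidation followed in the same flask by Wittig olefination with the stabilised formyl ylide, which gives the (E)-trisubstituted enal; the labile α-stereocentre of the aldehyde is never exposed to base or isolation.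

Step 9
Reactants: 14 (2E,4R)-2,4-dimethylhex-2-enal
Product: 16 (3E,5E,7R)-5,7-dimethylnona-3,5-dien-1-yne, via TMS-dienyne 15 (not isolated)
Conditions: (EtO)2P(O)CH2C≡CSiMe3, LiN(SiMe3)2, THF, –78 → 0 °C; then K2CO3 (cat.), MeOH, rt
Reagents that add atoms: diethyl [3-(trimethylsilyl)prop-2-yn-1-yl]phosphonate, CCOP(=O)(CC#C[Si](C)(C)C)OCC
Why: Horner–Wadsworth–Emmons olefination with the silylpropargyl phosphonate gives the (E)-enyne, and carbonate/methanol then removes the alkynyl silane in the same flask.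

Step 10
Reactants: 11 (3aR,4R,7aR)-5,6-dichloro-4-(hydroxymethyl)-2,2,7a-trimethyl-3a,4-dihydro-1,3-benzodioxol-7(7aH)-one; 16 (3E,5E,7R)-5,7-dimethylnona-3,5-dien-1-yne
Product: 18 7,8-acetonide (7,8-O-isopropylidene derivative) of (7R,8R,8aR)-5-chloro-3-[(1E,3E,5R)-3,5-dimethylhepta-1,3-dien-1-yl]-7,8-dihydroxy-7-methyl-1,7,8,8a-tetrahydro-6H-isochromen-6-one, via alkynyl enone 17 (not isolated)
Conditions: PdCl2(PPh3)2 (5 mol %), CuI (10 mol %), Et3N, THF, degassed, 45 °C; then DBU (0.2 equiv), rt
Reagents that add atoms: none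
Why: Sonogashira coupling, in which zerovalent palladium inserts only into the β C–Cl bond (a vinylogous acyl chloride) while the α-chloride stays; DBU then triggers 6-endo-dig oxa-conjugate (1,6-) addition of the primary hydroxyl to the δ-carbon of the ynenone, and the acetonide keeps the C8 oxygen from competing.

Step 11
Reactants: 18 7,8-acetonide of the diol
Product: 19 (7R,8R,8aR)-5-chloro-3-[(1E,3E,5R)-3,5-dimethylhepta-1,3-dien-1-yl]-7,8-dihydroxy-7-methyl-1,7,8,8a-tetrahydro-6H-isochromen-6-one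
Conditions: TFA/H2O/THF (1:1:2), 0 °C → rt
Reagents that add atoms: none
Why: Acid-catalysed acetonide hydrolysis; the push–pull dienone ether (a vinylogous ester) tolerates cold aqueous acid and no stereocentre is touched.

Step 12
Reactants: 19 (7R,8R,8aR)-5-chloro-3-[(1E,3E,5R)-3,5-dimethylhepta-1,3-dien-1-yl]-7,8-dihydroxy-7-methyl-1,7,8,8a-tetrahydro-6H-isochromen-6-one
Product: 20 (7R,8R,8aR)-5-chloro-3-[(1E,3E,5R)-3,5-dimethylhepta-1,3-dien-1-yl]-7-hydroxy-7-methyl-6-oxo-6,7,8,8a-tetrahydro-1H-isochromen-8-yl acetate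
Conditions: Ac2O (1.2 equiv), pyridine, DMAP (5 mol %), CH2Cl2, 0 °C
Reagents that add atoms: acetic anhydride, CC(=O)OC(C)=O
Why: Selective acylation (DMAP nucleophilic catalysis) of the secondary C8 hydroxyl over the hindered tertiary C7 hydroxyl; short reaction time at 0 °C avoids elimination of the new β-acetoxy group.

## Compound list

1 | D-erythrono-1,4-lactone, (3R,4R)-3,4-dihydroxyoxolan-2-one | O=C1[C@H](O)[C@H](O)CO1 | starting material
2 | (3aR,6aR)-2,2-dimethyldihydrofuro[3,4-d][1,3]dioxol-4(3aH)-one | O=C1[C@@H]2OC(C)(C)O[C@@H]2CO1 | intermediate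
3 | lithium enolate of 2, lithium (6aR)-2,2-dimethyl-6,6a-dihydrofuro[3,4-d][1,3]dioxol-4-olate | [Li+].[O-]C1=C2OC(C)(C)O[C@@H]2CO1 | intermediate (not isolated)
4 | (3aR,6aR)-2,2,3a-trimethyldihydrofuro[3,4-d][1,3]dioxol-4(3aH)-one | O=C1[C@]2(C)OC(C)(C)O[C@@H]2CO1 | intermediate
5 | (4R,5R)-5-(hydroxymethyl)-N-methoxy-N,2,2,4-tetramethyl-1,3-dioxolane-4-carboxamide | CON(C)C(=O)[C@]1(C)OC(C)(C)O[C@@H]1CO | intermediate
6 | (4R,5S)-5-formyl-N-methoxy-N,2,2,4-tetramethyl-1,3-dioxolane-4-carboxamide | CON(C)C(=O)[C@]1(C)OC(C)(C)O[C@@H]1C=O | intermediate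
7 | (4R,5R)-N-methoxy-N,2,2,4-tetramethyl-5-(oxiran-2-yl)-1,3-dioxolane-4-carboxamide (both oxirane epimers) | CON(C)C(=O)[C@]1(C)OC(C)(C)O[C@@H]1C2CO2 | intermediate
8 | trichloroethylene | ClC=C(Cl)Cl | starting material
9 | trichlorovinyllithium | [Li]C(Cl)=C(Cl)Cl | intermediate (not isolated)
10 | 2,3,3-trichloro-1-[(4R,5R)-2,2,4-trimethyl-5-(oxiran-2-yl)-1,3-dioxolan-4-yl]prop-2-en-1-one (both oxirane epimers) | ClC(Cl)=C(Cl)C(=O)[C@]1(C)OC(C)(C)O[C@@H]1C2CO2 | intermediate
11 | (3aR,4R,7aR)-5,6-dichloro-4-(hydroxymethyl)-2,2,7a-trimethyl-3a,4-dihydro-1,3-benzodioxol-7(7aH)-one | ClC1=C(Cl)C(=O)[C@]2(C)OC(C)(C)O[C@@H]2[C@H]1CO | intermediate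
12 | (R)-2-methylbutan-1-ol | CC[C@@H](C)CO | starting material
13 | (R)-2-methylbutanal | CC[C@@H](C)C=O | intermediate (not isolated)
14 | (2E,4R)-2,4-dimethylhex-2-enal | CC[C@@H](C)/C=C(C)/C=O | intermediate
15 | trimethyl[(3E,5E,7R)-5,7-dimethylnona-3,5-dien-1-yn-1-yl]silane | CC[C@@H](C)/C=C(C)/C=C/C#C[Si](C)(C)C | intermediate (not isolated)
16 | (3E,5E,7R)-5,7-dimethylnona-3,5-dien-1-yne | CC[C@@H](C)/C=C(C)/C=C/C#C | intermediate
17 | (3aR,4R,7aR)-6-chloro-5-[(3E,5E,7R)-5,7-dimethylnona-3,5-dien-1-yn-1-yl]-4-(hydroxymethyl)-2,2,7a-trimethyl-3a,4-dihydro-1,3-benzodioxol-7(7aH)-one | CC[C@@H](C)/C=C(C)/C=C/C#CC1=C(Cl)C(=O)[C@]2(C)OC(C)(C)O[C@@H]2[C@H]1CO | intermediate (not isolated)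
18 | 7,8-acetonide of (7R,8R,8aR)-5-chloro-3-[(1E,3E,5R)-3,5-dimethylhepta-1,3-dien-1-yl]-7,8-dihydroxy-7-methyl-1,7,8,8a-tetrahydro-6H-isochromen-6-one | CC[C@@H](C)/C=C(C)/C=C/C1=CC2=C(Cl)C(=O)[C@]3(C)OC(C)(C)O[C@@H]3[C@H]2CO1 | intermediate
19 | (7R,8R,8aR)-5-chloro-3-[(1E,3E,5R)-3,5-dimethylhepta-1,3-dien-1-yl]-7,8-dihydroxy-7-methyl-1,7,8,8a-tetrahydro-6H-isochromen-6-one | CC[C@@H](C)/C=C(C)/C=C/C1=CC2=C(Cl)C(=O)[C@](C)(O)[C@H](O)[C@H]2CO1 | intermediate
20 | (7R,8R,8aR)-5-chloro-3-[(1E,3E,5R)-3,5-dimethylhepta-1,3-dien-1-yl]-7-hydroxy-7-methyl-6-oxo-6,7,8,8a-tetrahydro-1H-isochromen-8-yl acetate | CC[C@@H](C)/C=C(C)/C=C/C1=CC2=C(Cl)C(=O)[C@](C)(O)[C@H](OC(C)=O)[C@H]2CO1 | target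

## Step count and risk

Total steps: 12. Longest linear sequence: 10 steps (steps 1–7, then 10, 11, 12, from 1); the side chain (steps 8 and 9) joins at step 10.

Most likely to fail, with fallbacks:

**Step 7 (radical ring closure).** Trivalent titanium may reduce the electron-poor trichlorovinyl ketone in competition with the epoxide. The radical may also close 5-exo at the α-carbon, or be reduced and deoxygenated before it cyclises. The C8a selectivity is predicted, not proven; a minor epimer would be removed at 11. The fallback sets out from 7 and returns at 18. It keeps the titanium radical closure but uses an alkyne acceptor and moves the α-chlorine to the end. Lithium chloroacetylide (from cis-1,2-dichloroethene and MeLi) converts 7 into 3-chloro-1-[(4R,5R)-2,2,4-trimethyl-5-(oxiran-2-yl)-1,3-dioxolan-4-yl]prop-2-yn-1-one F1. Cp2TiCl then gives the C8a radical, which closes 6-endo-dig on the chlorine-bearing alkyne carbon; the vinyl radical takes hydrogen from THF to give (3aR,4R,7aR)-5-chloro-4-(hydroxymethyl)-2,2,7a-trimethyl-3a,4-dihydro-1,3-benzodioxol-7(7aH)-one F2. Coupling and ring closure with 16 as in step 10 gives the 5-deschloro analogue of 18 F3. N-Chlorosuccinimide then chlorinates the vinylogous α-carbon C5 to give 18.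

**Step 6 (carbenoid acylation).** Trichlorovinyllithium may lose LiCl (to dichloroacetylene, a hazard) faster than it adds to the hindered amide. The fallback sets out from 7 and returns at 10. DIBAL-H at –78 °C reduces 7 to (4R,5R)-2,2,4-trimethyl-5-(oxiran-2-yl)-1,3-dioxolane-4-carbaldehyde F4. The far more electrophilic aldehyde takes up 9 at –100 °C to give 2,3,3-trichloro-1-[2,2,4-trimethyl-5-(oxiran-2-yl)-1,3-dioxolan-4-yl]prop-2-en-1-ol with the dioxolane configuration of 7 (carbinol epimers) F5. Dess–Martin oxidation gives 10.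

**Step 10 (coupling and pyran closure).** Oxidative addition into the vinylic C–Cl bond may be slow, 16 may dimerise oxidatively, or the hydroxyl may close 5-exo. The fallback sets out from 14 (and uses 11) and returns at 18. It forms C4a–C4 by enolate addition–elimination and closes the pyran by dehydration. Wittig reaction of 14 with Ph3P=CHC(O)CH3 gives (3E,5E,7R)-5,7-dimethylnona-3,5-dien-2-one F6. Its kinetic lithium enolate (LiN(i-Pr)2, 2.2 equiv, the first equivalent taken by the hydroxyl of 11) displaces the β-chloride of 11 to give (3aR,4R,7aR)-6-chloro-5-[(3E,5E,7R)-5,7-dimethyl-2-oxonona-3,5-dien-1-yl]-4-(hydroxymethyl)-2,2,7a-trimethyl-3a,4-dihydro-1,3-benzodioxol-7(7aH)-one F7. PPTS in toluene at 60 °C closes the hemiketal and dehydrates it to 18.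

Further compounds
F1 | step 7 | 3-chloro-1-[(4R,5R)-2,2,4-trimethyl-5-(oxiran-2-yl)-1,3-dioxolan-4-yl]prop-2-yn-1-one | ClC#CC(=O)[C@]1(C)OC(C)(C)O[C@@H]1C2CO2
F2 | step 7 | (3aR,4R,7aR)-5-chloro-4-(hydroxymethyl)-2,2,7a-trimethyl-3a,4-dihydro-1,3-benzodioxol-7(7aH)-one | ClC1=CC(=O)[C@]2(C)OC(C)(C)O[C@@H]2[C@H]1CO
F3 | step 7 | 5-deschloro analogue of 18 | CC[C@@H](C)/C=C(C)/C=C/C1=CC2=CC(=O)[C@]3(C)OC(C)(C)O[C@@H]3[C@H]2CO1
F4 | step 6 | (4R,5R)-2,2,4-trimethyl-5-(oxiran-2-yl)-1,3-dioxolane-4-carbaldehyde | O=C[C@]1(C)OC(C)(C)O[C@@H]1C2CO2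
F5 | step 6 | 2,3,3-trichloro-1-[2,2,4-trimethyl-5-(oxiran-2-yl)-1,3-dioxolan-4-yl]prop-2-en-1-ol with the dioxolane configuration of 7 (carbinol epimers) | OC(C(Cl)=C(Cl)Cl)[C@]1(C)OC(C)(C)O[C@@H]1C2CO2
F6 | step 10 | (3E,5E,7R)-5,7-dimethylnona-3,5-dien-2-one | CC[C@@H](C)/C=C(C)/C=C/C(C)=O
F7 | step 10 | (3aR,4R,7aR)-6-chloro-5-[(3E,5E,7R)-5,7-dimethyl-2-oxonona-3,5-dien-1-yl]-4-(hydroxymethyl)-2,2,7a-trimethyl-3a,4-dihydro-1,3-benzodioxol-7(7aH)-one | CC[C@@H](C)/C=C(C)/C=C/C(=O)CC1=C(Cl)C(=O)[C@]2(C)OC(C)(C)O[C@@H]2[C@H]1CO
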